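# Proposed synthesis of (2S)-6,8-diprenylnaringenin by aryne annulation with a chiral β-silyloxy ester

## The problem

6,8-Diprenylnaringenin 21 is a flavanone in which a fully substituted phloroglucinol ring A (oxygens at C5, C7 and C8a, prenyl groups at C6 and C8, the ketone carbon C4 on C4a) is fused through O1–C8a and C4–C4a to the dihydropyranone ring C, which carries the 4-hydroxyphenyl ring B at C2. C2 (S) is the only stereocentre, so nothing in the molecule can relay it and a reagent or catalyst has to set it. Once set it has to be guarded, because a flavanone opens to the 2'-hydroxychalcone by E1cB cleavage of C2–O1 under base and can ionise at the benzylic C2–O1 bond under strong acid, and both paths racemise it. Each prenyl group sits beside a phenol, so acid closes them to chromans, electrophilic halogen attacks the trisubstituted alkenes and hydrogenolysis is excluded. Ring A is hexasubstituted, and the order of its six substituents has to be fixed without isomer mixtures, for which the mirror symmetry of 2,4-diprenylphloroglucinol 3 is the natural aid. The feature that invites an unusual ring closure is the pair of neighbouring ring A carbons C8a and C4a: C8a bears the nucleophile-derived O1 and has the C8 prenyl group as its other neighbour, whereas C4a bears the electrophile-derived C4 and has the C5 oxygen as its other neighbour. This is the pattern left when an oxygen nucleophile and a tethered acyl group add across an aryne C4a≡C8a that is polarised by a flanking alkoxy group, and the C2–C3–C4 unit that supplies both atoms can receive its stereocentre beforehand by a reliable ketone reduction.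

## Retrosynthesis

**21 ⇒ 20.** Only three acetal C–O bonds are cut: the three phenols of 21 are masked as methoxymethyl ethers in 20. The choice follows from the step before. The masks must survive fluoride, a naked alkoxide and an aryl carbanion, which excludes silyl ethers and esters, and they must come off without hydrogenolysis, which excludes benzyl ethers beside two prenyl groups. Compound 20 is no simpler in skeleton than 21, but it is the form in which ring C can be closed. The forward reaction asked for is a short, mild acidic methanolysis that leaves the prenyl groups and C2 alone.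

**20 ⇒ 10 + 16.** The two bonds that join ring C to ring A, O1–C8a and C4–C4a, are cut together. The neighbouring cuts are weaker: cutting O1–C2 (oxa-Michael closure of a chalcone) or C2–C3 (aldol-type closure) would create C2 during ring formation and in equilibrium with the open form, and cutting C4–C4a alone (Friedel–Crafts or Fries chemistry) needs strong acid beside prenyl groups. The double cut leaves C2 untouched and gives two halves of similar size: ring A becomes the ortho-silylaryl triflate 10, the latent form of aryne 17, and C2–C4 with ring B becomes silyl ether 16 of hydroxy ester 15, the latent form of alkoxide 18. In the forward sense 18 has to add to C8a of 17 and the resulting C4a carbanion 19 has to acylate its own ester. This asks for addition at C8a and not at C4a, which the C5 oxygen should direct, for acylation faster than protonation, hence the proton-free silyl ether 16 in place of free 15, and for capture of 18 by the aryne faster than its retro-aldol cleavage.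

**16 ⇒ 15 ⇒ 14 ⇒ 12 + 13, and 12 ⇒ 11.** The O–Si bond of 16 is cut first, which leads to hydroxy ester 15. The C2–H bond of 15 is then traced to β-keto ester 14, so that C2 is set by catalyst-controlled transfer hydrogenation of an aryl ketone and not during a ring closure. Cutting the C3–C4 bond of 14 (Claisen condensation) leads to acetophenone 12 and dimethyl carbonate 13, and 12 is the methoxymethyl ether of 4'-hydroxyacetophenone 11. Each precursor is simpler than the one before, and the forward reactions are routine and give a fragment with one stereocentre and no other sensitive group.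

**10 ⇒ 9 ⇒ 5 ⇒ 4.** The two acetals of 10 are removed to give diphenol 9. The ortho pair C–Si and C–OTf of 9 is traced to aryl bromide 5 through bromine–lithium exchange to aryllithium 6, a 1,3 O→C silyl shift to phenoxide 7 and triflation to 8. This sequence chooses by itself which oxygen becomes the triflate, namely the one that gave up its silicon, and the two silyloxy groups flanking C–Br in 5 are related by a mirror plane, so only one product can form. Directed metalation of a tris-acetal would place silicon equally well but could not tell the three oxygens apart. Bromide 5 is the tris-silyl ether of bromotriol 4, a much simpler compound; the forward sequence must run the exchange, the shift and the triflation in one flask at low temperature.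

**4 ⇒ 3 ⇒ 1 + 2.** The C–Br bond is cut at the only unsubstituted ring position of 3, so no choice of site arises. Cutting the two aryl–prenyl bonds then leads to phloroglucinol 1 and prenyl bromide 2, both commodity chemicals. After the first C-prenylation the two open positions of the ring are equivalent, so the dialkylation has a problem of degree but not of regiochemistry, and the forward reaction is asked only to stop at two prenyl groups on carbon.

## Roads not taken

**Alternative 1: [3+3] construction of ring A.** The cut runs through C5–C6 and C8–C8a inside ring A. In the forward key step the trimethylsilyl enol ether A2 of 2,10-dimethylundeca-2,9-dien-6-one A1 is C-acylated twice by malonyl dichloride A3 and the product enolises to 2,4-diprenylphloroglucinol A4, which is the same substance as 3. Its merit is that both prenyl groups are already in the ketone, so ring A is formed with no statistical alkylation and no separation from mono- and triprenylated material; in this respect it is better than step 1 of the chosen plan. Its weak points are that such acylations of ketone enol derivatives commonly end in C- then O-acylation and give a pyranone instead of the carbocycle, that the second C-acylation needs enolisation towards the other α-carbon, that the HCl released meets two acid-sensitive trisubstituted alkenes, and that A1 itself takes two to three steps to prepare. In comparison, this road ends at ring A and says nothing about ring C or C2, so it can replace only the first step of the chosen plan and not its idea. Against its regiocontrol the chosen plan sets one operation from two commodity chemicals with recycling of the monoprenyl fraction, and a stepwise ortho-metalation fallback in which every step is precedented.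

**Alternative 2: asymmetric Petasis–Ferrier rearrangement.** The cut is C2–C3. In the forward key step the 2-aryl-4-methylene-1,3-benzodioxine A5 is ionised by a chiral acid at its acetal carbon; the aryl-stabilised oxocarbenium ion and the tethered C4 enolate recombine to form C2–C3, which turns the dioxine into ring C, sets C2 and gives the tris(tert-butyldimethylsilyl) ether A6. Its merits are that ring A is complete before the key step, so no regiochemical question arises, that the stereocentre is made catalytically in the ring-forming step, and that the silyl ethers come off without acid. Its weak points are several. Enantiocontrol over a long-lived oxocarbenium ion stabilised by a 4-silyloxyphenyl group and held only by ion pairing has no close model, so reactivity and selectivity would both be new. Making A5 requires carbonyl methylenation on a fully substituted ring A. The acid promoter meets the prenyl groups, the oxocarbenium ion can fragment to aldehyde and phenol, and fluoride deprotection at the end generates phenoxides that can open the flavanone. In comparison, this road has two unknowns in one step, whereas the chosen plan has one (reactivity), because its stereocentre comes from a standard ketone reduction and is only carried through. Alternative 2 is better in avoiding the aryne regiochemistry and an acidic last step; the chosen plan answers with the inductive bias of the C5 oxygen and the established mild acidic unmasking of prenylated flavanones.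

**Alternative 3: carbonylative flavone annulation, then asymmetric reduction.** The cuts are C4a–C4, C3–C4 and O1–C2. In the forward key step PdCl2(PPh3)2-catalysed coupling of 2-iodo-4,6-diprenylphloroglucinol A7, carbon monoxide A9 and 1-ethynyl-4-(methoxymethoxy)benzene A8 gives an ynone, and an ortho hydroxyl adds to it to close ring C as flavone A10. Its merits are that the ring-forming step is known chemistry on ortho-iodophenols, needs no protection on ring A and forms three bonds at once, so its key step is safer than the one chosen here. Its weak points are that iodination of the diprenyl triol faces the same alkene problem as the bromination in the chosen plan, that cyclisation can also go 5-exo to the aurone, and above all that the stereocentre is still missing after the key step. It would have to come from an enantioselective 1,4-reduction of the C2=C3 bond of A10, which carries a chelated C5 hydroxyl and two reducible prenyl alkenes; that reaction class is thinly developed, prone to over-reduction at C4, and run under basic hydride conditions that threaten the configuration of the product. In comparison, alternative 3 moves the unsolved problem from ring closure to the stereocentre, whereas the chosen plan accepts an unprecedented ring closure but settles the stereocentre first, by a dependable reaction, and has a chalcone-based fallback built from known reactions.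

Key step: step 10

Remark on the chemistry: the sense of induction in step 8 is assigned by analogy with simple aryl alkyl ketones, for which RuCl(p-cymene)[(S,S)-TsDPEN] gives the (S)-carbinol; the priority order O > aryl > CH2 is the same at this carbon in 15, 16, 20 and 21, so (S) remains (S).

## Route

Step 1
Reactants: 1 phloroglucinol; 2 prenyl bromide (1-bromo-3-methylbut-2-ene)
Product: 3 2,4-bis(3-methylbut-2-en-1-yl)benzene-1,3,5-triol (2,4-diprenylphloroglucinol)
Conditions: 2 (2.0 equiv), 10% aq KOH, 0 °C; chromatography, monoprenyl fraction resubmitted
Reagents that add atoms: none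
Why: Base-mediated C-alkylation of an ambident phenolate: in water the phloroglucinolate takes the allylic bromide at carbon, and after the first prenylation the two open ring positions are equivalent, so dialkylation on carbon can only give the 2,4-pattern and the task is reduced to separating 3 from under- and over-alkylated material.

Step 2
Reactants: 3 2,4-diprenylphloroglucinol
Product: 4 2-bromo-4,6-bis(3-methylbut-2-en-1-yl)benzene-1,3,5-triol
Conditions: NBS (1.0 equiv), CH2Cl2/THF, −78 °C
Reagents that add atoms: N-bromosuccinimide, O=C1CCC(=O)N1Br
Why: Electrophilic aromatic bromination: the single ring C–H is activated by two ortho and one para hydroxyl groups and should take up bromine at low temperature much faster than the trisubstituted alkenes; ring halogenation of terpenyl resorcinols in the presence of their alkenes is the precedent, and one equivalent of reagent at −78 °C limits bromoetherification.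

Step 3
Reactants: 4 2-bromo-4,6-diprenylphloroglucinol
Product: 5 2-bromo-4,6-bis(3-methylbut-2-en-1-yl)-1,3,5-tris(trimethylsilyloxy)benzene
Conditions: HMDS, THF, 65 °C; evaporation, used crude
Reagents that add atoms: hexamethyldisilazane, C[Si](C)(C)N[Si](C)(C)C
Why: O-silylation of phenols with hexamethyldisilazane; the only by-product is ammonia, so the moisture-sensitive tris-silyl ether can be taken on after evaporation.

Step 4
Reactants: 5 tris(trimethylsilyl) ether of 4
Product: 9 3,5-dihydroxy-2,4-bis(3-methylbut-2-en-1-yl)-6-(trimethylsilyl)phenyl trifluoromethanesulfonate, via aryllithium 6 (not isolated), via lithium phenoxide 7 (not isolated), via bis(silyl ether) triflate 8 (not isolated)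
Conditions: n-BuLi, THF, −78 °C; Tf2O, −78 °C; then MeOH, citric acid (cat.), 0 °C
Reagents that add atoms: trifluoromethanesulfonic anhydride, O=S(=O)(OS(=O)(=O)C(F)(F)F)C(F)(F)F
Why: Bromine–lithium exchange gives 6, whose neighbouring O-silyl group migrates to carbon (retro-Brook 1,3 O→C shift) to give phenoxide 7; the two flanking silyloxy groups are equivalent, so one product results and only the oxygen that lost its silicon is triflated (8). Weakly acidic methanolysis then removes the two labile aryl O-silyl groups without touching C–Si or O–Tf and without forming a phenoxide beside the C–Si bond; this sequence is the standard entry to ortho-silylaryl triflates.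

Step 5
Reactants: 9 diphenol silyl triflate
Product: 10 3,5-bis(methoxymethoxy)-2,4-bis(3-methylbut-2-en-1-yl)-6-(trimethylsilyl)phenyl trifluoromethanesulfonate
Conditions: MOMCl, i-Pr2NEt, CH2Cl2, 0 °C → rt
Reagents that add atoms: chloromethyl methyl ether, COCCl
Why: O-alkylation of the two phenols with an α-chloro ether and a hindered amine (methoxymethyl protection); the weak amine base and the very reactive electrophile keep the concentration of free phenoxide low, which matters because a naked phenoxide beside the C–Si bond could shift silicon from carbon to oxygen and expel triflate. O-sulfonylation of hydroxy silyl triflates of this kind under amine bases, the entry to 3-triflyloxyaryne precursors, is the close precedent.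

Step 6
Reactants: 11 4'-hydroxyacetophenone
Product: 12 1-[4-(methoxymethoxy)phenyl]ethan-1-one
Conditions: MOMCl, i-Pr2NEt, CH2Cl2, 0 °C → rt
Reagents that add atoms: chloromethyl methyl ether, COCCl
Why: Standard methoxymethyl protection of a phenol, chosen so that ring B carries the same mask as ring A and all three are removed together.

Step 7
Reactants: 12 4'-(methoxymethoxy)acetophenone; 13 dimethyl carbonate
Product: 14 methyl 3-[4-(methoxymethoxy)phenyl]-3-oxopropanoate
Conditions: NaH, 13 (3 equiv), THF, reflux; AcOH, 0 °C
Reagents that add atoms: none
Why: Crossed Claisen condensation of the ketone enolate with dimethyl carbonate, driven by deprotonation of the β-keto ester formed; the acetal is inert to NaH and the quench is kept weakly acidic.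

Step 8
Reactants: 14 β-keto ester
Product: 15 methyl (3S)-3-hydroxy-3-[4-(methoxymethoxy)phenyl]propanoate
Conditions: RuCl(p-cymene)[(S,S)-TsDPEN] (1 mol %), HCO2H/Et3N (5:2), EtOAc, rt
Reagents that add atoms: none
Why: Noyori–Ikariya asymmetric transfer hydrogenation: the Ru–H/N–H pair of the (S,S)-TsDPEN complex delivers hydrogen to the aryl ketone through the CH–π-organised six-membered transition state that gives (S)-carbinols from aryl alkyl ketones, which sets C2 as (S); the buffered formic acid medium should spare the aryl acetal.

Step 9
Reactants: 15 (S)-hydroxy ester
Product: 16 methyl (3S)-3-[4-(methoxymethoxy)phenyl]-3-(trimethylsilyloxy)propanoate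
Conditions: HMDS, TMSCl (cat.), CH2Cl2, rt; filtration, high vacuum
Reagents that add atoms: hexamethyldisilazane, C[Si](C)(C)N[Si](C)(C)C
Why: Silylation of the secondary alcohol with hexamethyldisilazane; it removes the O–H proton from the key step and turns the alkoxide into a species that fluoride releases on demand, and the stereocentre is not involved.

Step 10
Reactants: 10 bis(methoxymethyl) silyl triflate; 16 (S)-silyloxy ester
Product: 20 (2S)-5,7-bis(methoxymethoxy)-2-[4-(methoxymethoxy)phenyl]-6,8-bis(3-methylbut-2-en-1-yl)chroman-4-one, via aryne 17 (not isolated), via caesium alkoxide 18 (not isolated), via aryl carbanion 19 (not isolated)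
Conditions: 16 (1.2 equiv), CsF (1.1 equiv), 18-crown-6, THF, slow addition of 10, 0 °C → rt; pH 7 buffer
Reagents that add atoms: none
Why: Proposed new method: fluoride strips the trimethylsilyl groups of 10 and 16, so aryne 17 and the naked alkoxide 18 are released side by side in a medium without O–H or N–H protons; 18 adds to C8a, the aryne carbon remote from the C5 oxygen, because the inductively withdrawing C5–O bond makes C4a the better site for the developing negative charge, and this bias should outweigh the hindrance of the C8 prenyl group. The carbanion 19 then attacks its own ester carbonyl and closes ring C by 6-exo-trig addition–elimination, forming C4–C4a after O1–C8a. The expelled methoxide is silylated by a further molecule of 10 or 16 (releasing more 17 or 18), so little more than one equivalent of fluoride suffices and the end point holds methoxytrimethylsilane instead of a free base, which shields the product from E1cB opening of C2–O1 and hence from racemisation. The closest known reactions are the fluoride-induced annulation of arynes with salicylate esters to xanthones and the acyl transfer that turns arynes and carboxylic acids into ortho-hydroxyaryl ketones; new here are an aliphatic secondary alkoxide as nucleophile and a β-oxygenated ester as acyl donor. No stereocentre is created: no bond to C2 is made or broken, so the (S) configuration from step 8 is carried over unchanged. The step needs regioselectivity (C8a against C4a), secured by the C5 methoxymethoxy group, and chemoselectivity for acylation over protonation, retro-aldol cleavage and ene reaction with the prenyl groups, secured by the proton-free release of 18 from its silyl ether, the low stationary concentrations of 17 and 18, and the six-membered transition state of the acyl transfer.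

Step 11
Reactants: 20 tris(methoxymethyl) ether
Product: 21 (2S)-5,7-dihydroxy-2-(4-hydroxyphenyl)-6,8-bis(3-methylbut-2-en-1-yl)chroman-4-one (6,8-diprenylnaringenin)
Conditions: HCl (1.25 M in MeOH), 0 °C → rt
Reagents that add atoms: none
Why: Acid-catalysed acetal methanolysis to dimethoxymethane; dilute HCl in methanol near room temperature is the established way to unmask prenylated flavanones, is too mild to ionise C2–O1, and is stopped as soon as the hindered C7 ether is gone to limit chroman formation.

## Compound list

1 | phloroglucinol (benzene-1,3,5-triol) | Oc1cc(O)cc(O)c1 | starting material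
2 | prenyl bromide (1-bromo-3-methylbut-2-ene) | CC(C)=CCBr | starting material
3 | 2,4-bis(3-methylbut-2-en-1-yl)benzene-1,3,5-triol | CC(C)=CCc1c(O)cc(O)c(CC=C(C)C)c1O | intermediate
4 | 2-bromo-4,6-bis(3-methylbut-2-en-1-yl)benzene-1,3,5-triol | CC(C)=CCc1c(O)c(Br)c(O)c(CC=C(C)C)c1O | intermediate
5 | 2-bromo-4,6-bis(3-methylbut-2-en-1-yl)-1,3,5-tris(trimethylsilyloxy)benzene | CC(C)=CCc1c(O[Si](C)(C)C)c(Br)c(O[Si](C)(C)C)c(CC=C(C)C)c1O[Si](C)(C)C | intermediate
6 | 2-lithio-4,6-bis(3-methylbut-2-en-1-yl)-1,3,5-tris(trimethylsilyloxy)benzene | CC(C)=CCc1c(O[Si](C)(C)C)c([Li])c(O[Si](C)(C)C)c(CC=C(C)C)c1O[Si](C)(C)C | intermediate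
7 | lithium 2,4-bis(3-methylbut-2-en-1-yl)-3,5-bis(trimethylsilyloxy)-6-(trimethylsilyl)phenoxide | CC(C)=CCc1c([O-])c([Si](C)(C)C)c(O[Si](C)(C)C)c(CC=C(C)C)c1O[Si](C)(C)C.[Li+] | intermediate
8 | 2,4-bis(3-methylbut-2-en-1-yl)-3,5-bis(trimethylsilyloxy)-6-(trimethylsilyl)phenyl trifluoromethanesulfonate | CC(C)=CCc1c(OS(=O)(=O)C(F)(F)F)c([Si](C)(C)C)c(O[Si](C)(C)C)c(CC=C(C)C)c1O[Si](C)(C)C | intermediate
9 | 3,5-dihydroxy-2,4-bis(3-methylbut-2-en-1-yl)-6-(trimethylsilyl)phenyl trifluoromethanesulfonate | CC(C)=CCc1c(OS(=O)(=O)C(F)(F)F)c([Si](C)(C)C)c(O)c(CC=C(C)C)c1O | intermediate
10 | 3,5-bis(methoxymethoxy)-2,4-bis(3-methylbut-2-en-1-yl)-6-(trimethylsilyl)phenyl trifluoromethanesulfonate | CC(C)=CCc1c(OCOC)c(CC=C(C)C)c(OS(=O)(=O)C(F)(F)F)c([Si](C)(C)C)c1OCOC | intermediate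
11 | 4'-hydroxyacetophenone | CC(=O)c1ccc(O)cc1 | starting material
12 | 1-[4-(methoxymethoxy)phenyl]ethan-1-one | CC(=O)c1ccc(OCOC)cc1 | intermediate
13 | dimethyl carbonate | COC(=O)OC | starting material
14 | methyl 3-[4-(methoxymethoxy)phenyl]-3-oxopropanoate | COC(=O)CC(=O)c1ccc(OCOC)cc1 | intermediate
15 | methyl (3S)-3-hydroxy-3-[4-(methoxymethoxy)phenyl]propanoate | COC(=O)C[C@@H](c1ccc(OCOC)cc1)O | intermediate
16 | methyl (3S)-3-[4-(methoxymethoxy)phenyl]-3-(trimethylsilyloxy)propanoate | COC(=O)C[C@@H](c1ccc(OCOC)cc1)O[Si](C)(C)C | intermediate
17 | 3,5-bis(methoxymethoxy)-4,6-bis(3-methylbut-2-en-1-yl)benzyne (aryne across C4a and C8a) | COCOC1=C(CC=C(C)C)C(OCOC)=C(CC=C(C)C)C#C1 | intermediate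
18 | caesium (1S)-3-methoxy-1-[4-(methoxymethoxy)phenyl]-3-oxopropan-1-olate | COC(=O)C[C@@H](c1ccc(OCOC)cc1)[O-].[Cs+] | intermediate
19 | caesium aryl carbanion at C4a of the O-arylated ester: methyl (3S)-3-[3,5-bis(methoxymethoxy)-2,4-bis(3-methylbut-2-en-1-yl)phenoxy]-3-[4-(methoxymethoxy)phenyl]propanoate metalated at C6 of the phenoxy ring | COC(=O)C[C@@H](c1ccc(OCOC)cc1)Oc1c(CC=C(C)C)c(OCOC)c(CC=C(C)C)c(OCOC)[c-]1.[Cs+] | intermediate
20 | (2S)-5,7-bis(methoxymethoxy)-2-[4-(methoxymethoxy)phenyl]-6,8-bis(3-methylbut-2-en-1-yl)chroman-4-one | CC(C)=CCc1c(OCOC)c(CC=C(C)C)c2c(c1OCOC)C(=O)C[C@@H](c1ccc(OCOC)cc1)O2 | intermediate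
21 | (2S)-5,7-dihydroxy-2-(4-hydroxyphenyl)-6,8-bis(3-methylbut-2-en-1-yl)chroman-4-one (6,8-diprenylnaringenin) | CC(C)=CCc1c(O)c(CC=C(C)C)c2c(c1O)C(=O)C[C@@H](c1ccc(O)cc1)O2 | target

## Step count and least certain steps

Total step count: 11. Longest linear sequence: 7 steps (steps 1–5, 10 and 11); the second branch (steps 6–9) joins at step 10.

**Step 10 (key step, new method).** Several processes can divert it. Carbanion 19 may be quenched by proton transfer, for example from an ester α-CH, before it acylates, which would leave an uncyclised aryl ether. Alkoxide 18 may undergo retro-aldol fragmentation, β-elimination or intermolecular transesterification before it meets the aryne. Addition may occur at C4a instead of C8a if the hindrance of the C8 prenyl group outweighs the inductive bias. Configuration may be lost by base-induced opening and reclosure of ring C if free alkoxide accumulates. The fallback uses known reaction types, sets out from 10 and returns at 20. Fluoride-induced aryne formation from 10 in the presence of acetic acid (CsF, THF, 100 °C) gives, by carboxylate O-arylation at C8a and acyl transfer to C4a, 1-[2-hydroxy-4,6-bis(methoxymethoxy)-3,5-bis(3-methylbut-2-en-1-yl)phenyl]ethan-1-one F1. Claisen–Schmidt condensation of F1 with commercial 4-(methoxymethoxy)benzaldehyde (KOH, EtOH) gives (E)-1-[2-hydroxy-4,6-bis(methoxymethoxy)-3,5-bis(3-methylbut-2-en-1-yl)phenyl]-3-[4-(methoxymethoxy)phenyl]prop-2-en-1-one F2. An enantioselective intramolecular oxa-Michael addition then closes ring C to 20, using a bifunctional cinchona-alkaloid thiourea catalyst whose quinine- or quinidine-derived form is selected for the (2S) series. In this fallback the stereocentre comes from the cyclisation catalyst and steps 6–9 are not needed.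

**Step 1.** Uncontrolled degree and site of alkylation (mono- and tri-C-prenylation, geminal dialkylation with dearomatisation, O-alkylation) may leave little 3. The fallback sets out from 1 and returns at 3. Exhaustive protection (MOMCl, NaH, DMF) gives 1,3,5-tris(methoxymethoxy)benzene F3. Directed ortho-lithiation between two acetal oxygens (n-BuLi, THF, 0 °C), transmetalation with CuI and quenching with 2 gives 1,3,5-tris(methoxymethoxy)-2-(3-methylbut-2-en-1-yl)benzene F4. A second identical lithiation–prenylation, at either of the two equivalent positions, gives 1,3,5-tris(methoxymethoxy)-2,4-bis(3-methylbut-2-en-1-yl)benzene F5. Acidic methanolysis (HCl, MeOH, rt) returns 3.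

**Step 2.** The brominating agent may attack a prenyl alkene with capture by the neighbouring phenol (bromoetherification), or ipso-bromination with dearomatisation may compete. The fallback sets out from 3 and returns at 4. Protection of 3 (MOMCl, i-Pr2NEt) gives the tris(methoxymethyl) ether already described as F5; if the fallback to step 1 is in use, F5 is taken directly. Lithiation of the last ring position, which lies between two acetal oxygens (n-BuLi, THF, 0 °C), and quenching with 1,2-dibromotetrachloroethane gives 2-bromo-1,3,5-tris(methoxymethoxy)-4,6-bis(3-methylbut-2-en-1-yl)benzene F6. No electrophilic bromine meets the alkenes, and acidic methanolysis returns 4.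

**Step 11.** Acid-catalysed cyclisation of a prenyl group onto a freshly liberated neighbouring phenol (chroman formation), addition of HCl or methanol to the alkenes, or slow loss of configuration during a prolonged reaction forced by the hindered C7 ether may occur. The fallback sets out from 9 and returns at 21. Mitsunobu allylation of 9 (allyl alcohol, PPh3, diisopropyl azodicarboxylate, THF, 0 °C → rt), chosen because it needs no carbonate base beside the C–Si bond, gives 3,5-bis(allyloxy)-2,4-bis(3-methylbut-2-en-1-yl)-6-(trimethylsilyl)phenyl trifluoromethanesulfonate F7. Annulation of F7 with 16 under the conditions of step 10 gives (2S)-5,7-bis(allyloxy)-2-[4-(methoxymethoxy)phenyl]-6,8-bis(3-methylbut-2-en-1-yl)chroman-4-one F8. The single remaining acetal is removed with HCl in methanol while both ring A oxygens are still capped, so that no phenol is available to cyclise onto a prenyl group, which gives (2S)-5,7-bis(allyloxy)-2-(4-hydroxyphenyl)-6,8-bis(3-methylbut-2-en-1-yl)chroman-4-one F9. Deallylation under neutral conditions with zerovalent palladium (Pd(PPh3)4, morpholine, THF, rt), which does not touch prenyl groups, gives 21.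

## Further compounds

F1 | step 10 | 1-[2-hydroxy-4,6-bis(methoxymethoxy)-3,5-bis(3-methylbut-2-en-1-yl)phenyl]ethan-1-one | CC(=O)c1c(O)c(CC=C(C)C)c(OCOC)c(CC=C(C)C)c1OCOC
F2 | step 10 | (E)-1-[2-hydroxy-4,6-bis(methoxymethoxy)-3,5-bis(3-methylbut-2-en-1-yl)phenyl]-3-[4-(methoxymethoxy)phenyl]prop-2-en-1-one | COCOc1ccc(/C=C/C(=O)c2c(O)c(CC=C(C)C)c(OCOC)c(CC=C(C)C)c2OCOC)cc1
F3 | step 1 | 1,3,5-tris(methoxymethoxy)benzene | COCOc1cc(OCOC)cc(OCOC)c1
F4 | step 1 | 1,3,5-tris(methoxymethoxy)-2-(3-methylbut-2-en-1-yl)benzene | CC(C)=CCc1c(OCOC)cc(OCOC)cc1OCOC
F5 | step 1 | 1,3,5-tris(methoxymethoxy)-2,4-bis(3-methylbut-2-en-1-yl)benzene | CC(C)=CCc1c(OCOC)cc(OCOC)c(CC=C(C)C)c1OCOC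
F6 | step 2 | 2-bromo-1,3,5-tris(methoxymethoxy)-4,6-bis(3-methylbut-2-en-1-yl)benzene | CC(C)=CCc1c(OCOC)c(Br)c(OCOC)c(CC=C(C)C)c1OCOC
F7 | step 11 | 3,5-bis(allyloxy)-2,4-bis(3-methylbut-2-en-1-yl)-6-(trimethylsilyl)phenyl trifluoromethanesulfonate | CC(C)=CCc1c(OCC=C)c(CC=C(C)C)c(OS(=O)(=O)C(F)(F)F)c([Si](C)(C)C)c1OCC=C
F8 | step 11 | (2S)-5,7-bis(allyloxy)-2-[4-(methoxymethoxy)phenyl]-6,8-bis(3-methylbut-2-en-1-yl)chroman-4-one | CC(C)=CCc1c(OCC=C)c(CC=C(C)C)c2c(c1OCC=C)C(=O)C[C@@H](c1ccc(OCOC)cc1)O2
F9 | step 11 | (2S)-5,7-bis(allyloxy)-2-(4-hydroxyphenyl)-6,8-bis(3-methylbut-2-en-1-yl)chroman-4-one | CC(C)=CCc1c(OCC=C)c(CC=C(C)C)c2c(c1OCC=C)C(=O)C[C@@H](c1ccc(O)cc1)O2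
A1 | alternative 1 | 2,10-dimethylundeca-2,9-dien-6-one | CC(C)=CCCC(=O)CCC=C(C)C
A2 | alternative 1 | 2,10-dimethyl-6-(trimethylsilyloxy)undeca-2,5,9-triene | CC(C)=CCC=C(O[Si](C)(C)C)CCC=C(C)C
A3 | alternative 1 | malonyl dichloride | O=C(Cl)CC(=O)Cl
A4 | alternative 1 | 2,4-bis(3-methylbut-2-en-1-yl)benzene-1,3,5-triol | CC(C)=CCc1c(O)cc(O)c(CC=C(C)C)c1O
A5 | alternative 2 | 5,7-bis(tert-butyldimethylsilyloxy)-2-[4-(tert-butyldimethylsilyloxy)phenyl]-4-methylene-6,8-bis(3-methylbut-2-en-1-yl)-4H-1,3-benzodioxine | C=C1OC(c2ccc(O[Si](C)(C)C(C)(C)C)cc2)Oc2c(CC=C(C)C)c(O[Si](C)(C)C(C)(C)C)c(CC=C(C)C)c(O[Si](C)(C)C(C)(C)C)c21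
A6 | alternative 2 | (2S)-5,7-bis(tert-butyldimethylsilyloxy)-2-[4-(tert-butyldimethylsilyloxy)phenyl]-6,8-bis(3-methylbut-2-en-1-yl)chroman-4-one | CC(C)=CCc1c(O[Si](C)(C)C(C)(C)C)c(CC=C(C)C)c2c(c1O[Si](C)(C)C(C)(C)C)C(=O)C[C@@H](c1ccc(O[Si](C)(C)C(C)(C)C)cc1)O2
A7 | alternative 3 | 2-iodo-4,6-bis(3-methylbut-2-en-1-yl)benzene-1,3,5-triol | CC(C)=CCc1c(O)c(I)c(O)c(CC=C(C)C)c1O
A8 | alternative 3 | 1-ethynyl-4-(methoxymethoxy)benzene | C#Cc1ccc(OCOC)cc1
A9 | alternative 3 | carbon monoxide | [C-]#[O+]
A10 | alternative 3 | 5,7-dihydroxy-2-[4-(methoxymethoxy)phenyl]-6,8-bis(3-methylbut-2-en-1-yl)chromen-4-one | CC(C)=CCc1c(O)c(CC=C(C)C)c2c(c1O)C(=O)C=C(c1ccc(OCOC)cc1)O2
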